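## Retrosynthetic overview
1. The two phenols are traced back to methyl ethers. The acetyl group is then removed as a Friedel–Crafts bond at the ring carbon para to one OMe and next to the chain. This leaves a 5-(10-phenyldecyl)resorcinol dimethyl ether.
2. The key disconnection is the aryl–CH2 bond. An aryl bromide carbon and an aldehyde carbonyl carbon are both electrophilic. The aldehyde is inverted to an alkyl carbanion equivalent as its NH2-hydrazone, nickel joins the two carbons, and N2 leaves. The CH2 therefore arrives at the final oxidation level with nothing to strip off.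
3. The ω-phenyl C10 aldehyde comes from ozonolysis of a terminal alkene, which comes from PhMgBr and an ω-bromoalkene under copper catalysis.
4. No ring is formed. Both benzene rings are bought intact.

Assumption: the SMILES holds no stereocentre and no stereogenic double bond, so the target is achiral and the route needs no stereocontrol.

## Route

Step 1
Reactants: 1 11-bromoundec-1-ene; 2 phenylmagnesium bromide
Product: 3 11-phenylundec-1-ene
Conditions: PhMgBr (1.3 equiv, THF), Li2CuCl4 (5 mol %), NMP (4 equiv), THF, 0 °C → rt, 12 h; aq NH4Cl
Reagents that add atoms: phenylmagnesium bromide (compound 2), Br[Mg]c1ccccc1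
Why: Kochi-type copper-catalysed Grignard cross-coupling, in which the phenyl cuprate formed in situ displaces the unhindered primary bromide and leaves the remote terminal alkene untouched; no stereocentre is formed.

Step 2
Reactants: 3 11-phenylundec-1-ene
Product: 5 10-phenyldecanal, via secondary ozonide 4 (not isolated)
Conditions: O3/O2, CH2Cl2, −78 °C to first blue colour; N2 purge; Me2S (5 equiv), −78 °C → rt
Reagents that add atoms: ozone, [O-][O+]=O
Why: Criegee ozonolysis with reductive work-up, in which the alkene reacts with ozone many orders of magnitude faster than the unactivated monoalkylbenzene ring, so only the terminal CH2 is cut off.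

Step 3
Reactants: 5 10-phenyldecanal; 6 1-bromo-3,5-dimethoxybenzene
Product: 9 1,3-dimethoxy-5-(10-phenyldecyl)benzene, via hydrazone 7 (not isolated), via alkyl diazene 8 (not isolated)
Conditions: (a) 5 added slowly to N2H4·H2O (1.2 equiv), THF, rt, 1 h, then 4 Å MS; (b) 6 (1.3 equiv), Ni(cod)2 (10 mol %), PMe3 (40 mol %), LiOt-Bu (2.5 equiv), THF/1,4-dioxane, 80 °C, 16 h, sealed tube, Ar
Reagents that add atoms: hydrazine monohydrate, NN.O (its nitrogen is held only by 7 and 8 and is lost as N2 before 9)
Why: Proposed new method: condensation gives the N-unsubstituted hydrazone 7, whose deprotonated form is a diaza-allyl anion carrying negative charge on the former carbonyl carbon (carbonyl umpolung, a traceless acyl-anion-type synthon), so after oxidative addition of 6 to zerovalent nickel the hydrazonide binds through nitrogen, slips from N to C, and reductive elimination from the divalent aryl(alkyl)nickel gives diazene 8, which the alkoxide deprotonates so that N2 leaves in a Wolff–Kishner-type step and the benzylic anion is protonated to 9; chelating diaza-allyl binding and the small, strongly donating PMe3 should block the site needed for β-hydride elimination and favour C- over N-arylation; the closest known reaction type is the Ni(cod)2/PMe3-catalysed denitrogenative cross-coupling of aromatic aldehyde hydrazones with aryl bromides, together with ruthenium-catalysed carbonyl additions in which aliphatic aldehyde hydrazones already act as alkyl carbanion equivalents, and the new element is the β-hydrogen-bearing aliphatic hydrazone; the stereocentre of 8 is transient and vanishes with N2.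

Step 4
Reactants: 9 1,3-dimethoxy-5-(10-phenyldecyl)benzene
Product: 10 1-[2,4-dimethoxy-6-(10-phenyldecyl)phenyl]ethan-1-one
Conditions: AcCl (1.05 equiv), AlCl3 (1.2 equiv), CH2Cl2, −10 → 0 °C, 1 h; ice/1 M HCl
Reagents that add atoms: acetyl chloride, CC(=O)Cl
Why: Friedel–Crafts acylation, in which the acylium ion attacks C4/C6 (equivalent by symmetry, para to one OMe and ortho to the other) rather than C2 between the two methoxy groups, while the far less nucleophilic terminal phenyl ring cannot compete for one equivalent of AcCl.

Step 5
Reactants: 10 1-[2,4-dimethoxy-6-(10-phenyldecyl)phenyl]ethan-1-one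
Product: 11 1-[2,4-dihydroxy-6-(10-phenyldecyl)phenyl]ethan-1-one (target)
Conditions: BBr3 (5 equiv), CH2Cl2, −78 °C → rt, 16 h; ice-water
Reagents that add atoms: none
Why: BBr3 aryl methyl ether cleavage (O-coordination, then SN2 of bromide at methyl), in which the ortho ether goes first through chelation to the ketone and the para ether follows with excess reagent at rt, while the ketone and the alkyl chain are inert.

## Compound list
1 | 11-bromoundec-1-ene | C=CCCCCCCCCCBr | starting material
2 | phenylmagnesium bromide | Br[Mg]c1ccccc1 | starting material
3 | 11-phenylundec-1-ene [(undec-10-en-1-yl)benzene] | C=CCCCCCCCCCc1ccccc1 | intermediate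
4 | 3-(9-phenylnonyl)-1,2,4-trioxolane (secondary ozonide, racemic, not isolated) | C1OOC(CCCCCCCCCc2ccccc2)O1 | intermediate
5 | 10-phenyldecanal | O=CCCCCCCCCCc1ccccc1 | intermediate
6 | 1-bromo-3,5-dimethoxybenzene | COc1cc(Br)cc(OC)c1 | starting material
7 | (E)-(10-phenyldecylidene)hydrazine (not isolated) | N/N=C/CCCCCCCCCc1ccccc1 | intermediate
8 | [1-(3,5-dimethoxyphenyl)-10-phenyldecyl]diazene (racemic, transient, not isolated) | COc1cc(cc(OC)c1)C(N=N)CCCCCCCCCc1ccccc1 | intermediate
9 | 1,3-dimethoxy-5-(10-phenyldecyl)benzene | COc1cc(CCCCCCCCCCc2ccccc2)cc(OC)c1 | intermediate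
10 | 1-[2,4-dimethoxy-6-(10-phenyldecyl)phenyl]ethan-1-one | CC(=O)c1c(OC)cc(OC)cc1CCCCCCCCCCc1ccccc1 | intermediate
11 | 1-[2,4-dihydroxy-6-(10-phenyldecyl)phenyl]ethan-1-one (achiral) | CC(=O)c1c(O)cc(O)cc1CCCCCCCCCCc1ccccc1 | target

## Count and risks
Total step count: 5. Longest linear sequence: 5 (1 → 3 → 5 → 9 → 10 → 11).

**Step 3 is the most likely to fail.** The aliphatic hydrazone may form the azine. It may be reduced early to 1-phenyldecane, be arylated at nitrogen, or lose a β-hydrogen from the C-bound nickel alkyl.

The fallback sets out from 5 and comes back at 9. Compound 5 is condensed with TsNHNH2 in MeOH to 4-methyl-N'-[(E)-10-phenyldecylidene]benzenesulfonohydrazide F1. F1 is heated with 6, Pd2(dba)3, XPhos and LiOt-Bu in 1,4-dioxane at 90 °C. Base-induced loss of sulfinate gives 1-diazo-10-phenyldecane F2, whose nucleophilic carbon attacks the arylpalladium bromide. Carbene migratory insertion followed by β-hydride elimination, which is productive here, gives 1,3-dimethoxy-5-[(1E)-10-phenyldec-1-en-1-yl]benzene F3. Hydrogenation of F3 (H2, Pd/C, EtOAc) gives 9.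

**Step 4 is the second risk.** Some acylation may occur at C2, AlCl3 may cleave the new ortho methoxy group, and any excess AcCl could acylate the terminal phenyl ring.

The fallback sets out from 9 and comes back at 10. NBS in MeCN at 0 °C brominates para to a methoxy group and gives 2-bromo-1,5-dimethoxy-3-(10-phenyldecyl)benzene F4, which can be purified to a single isomer. Bromine–lithium exchange with n-BuLi in THF at −78 °C gives [2,4-dimethoxy-6-(10-phenyldecyl)phenyl]lithium F5. Addition of N-methoxy-N-methylacetamide and a dilute HCl quench gives 10, with the position fixed by the halogen.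

**Step 5 is the third risk.** The methoxy group para to the boron-complexed ketone is deactivated, so the reaction may stall at the 2-hydroxy-4-methoxy ketone.

The fallback sets out from 9 and comes back at 11, so the ethers are cleaved before any ketone is present. BBr3 in CH2Cl2 converts 9 to 5-(10-phenyldecyl)benzene-1,3-diol F6. F6 is then C-acetylated with AcOH and BF3·OEt2 at 90 °C (Nencki-type acylation at the position ortho to one OH, para to the other and next to the chain) and gives 11 directly.

## Further compounds
F1 | step 3 | 4-methyl-N'-[(E)-10-phenyldecylidene]benzenesulfonohydrazide | Cc1ccc(cc1)S(=O)(=O)N/N=C/CCCCCCCCCc1ccccc1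
F2 | step 3 | 1-diazo-10-phenyldecane | [N-]=[N+]=CCCCCCCCCCc1ccccc1
F3 | step 3 | 1,3-dimethoxy-5-[(1E)-10-phenyldec-1-en-1-yl]benzene | COc1cc(/C=C/CCCCCCCCc2ccccc2)cc(OC)c1
F4 | step 4 | 2-bromo-1,5-dimethoxy-3-(10-phenyldecyl)benzene | COc1cc(OC)c(Br)c(CCCCCCCCCCc2ccccc2)c1
F5 | step 4 | [2,4-dimethoxy-6-(10-phenyldecyl)phenyl]lithium | COc1cc(OC)c([Li])c(CCCCCCCCCCc2ccccc2)c1
F6 | step 5 | 5-(10-phenyldecyl)benzene-1,3-diol | Oc1cc(O)cc(CCCCCCCCCCc2ccccc2)c1
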